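The constants used here come from no measurement; the flask was simulated.

Take the even split as the zero of the scale before choosing what goes on the next run. In these flasks X turns into L, L is caught by J to give J.L or by Q to give Q.L, and J.L passes reversibly to E.

    X → L (k1 = 5.80 /s, Ea1 = 51.0 kJ/mol)
    J + L → J.L (k2 = 7.56 × 10⁵ /M/s, Ea2 = 15.0 kJ/mol)
    Q + L → Q.L (k3 = 3.79 × 10⁵ /M/s, Ea3 = 12.0 kJ/mol)
    J.L ⇌ E (K4 = 1.27, k4 = 0.309 /s, Ea4 = 63.0 kJ/mol, ΔH4 = −63.0 kJ/mol)
    (constants at 0 °C)

| flask | X | J | Q | time | remark | temperature |
|---|---|---|---|---|---|---|
| birch | 0.20 mM | 2.00 equiv | 1.50 equiv (fed, over 2.5 s) | 3.0 s | the addition at −40 °C, then warmed to 0 °C; the feed brings no volume worth counting |  |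
| maple | 0.20 mM | 2.00 equiv | 1.50 equiv | 3.0 s | everything together at the start | 0 °C |
| ash | 0.20 mM | 2.00 equiv | 1.50 equiv (fed, over 2.5 s) | 3.0 s | all else is in the flask from the start; the feed brings no volume worth counting | 0 °C |
| alder | 0.20 mM | 2.00 equiv | 1.50 equiv | 3.0 s | everything together at the start at −40 °C, warmed to 0 °C at 2.5 s |  |
| cedar | 0.20 mM | 2.00 equiv | 1.50 equiv (in portions, 2, over 2.5 s) | 3.0 s | first portion at the start, last at 2.5 s | 0 °C |

- the flask that comes out highest in amount of J.L, in percent of the X charged, or "all alike" when all lie within 1.5 percentage points (birch / maple / ash / alder / cedar / all alike)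
- J.L at the end, in percent of the X charged, birch
- J.L at the end, in percent of the X charged, maple
- J.L at the end, in percent of the X charged, ash
- J.L at the end, in percent of the X charged, alder
- J.L at the end, in percent of the X charged, cedar

- the constants hold at 0 °C; other temperatures follow from the activation energies and enthalpies

With both charges whole at 0 °C, I reckoned 2.66 for the rate of capture of L by J over its rate of capture by Q. This is the split ratio S, a selectivity factor on which one marks an even split. J caught L far faster than X made it, so I held L at steady state and took the split of rates as the split of material. The share of L going to J is then S over one plus S, 72.7 %, and I committed to that for J.L and E together in maple, with the fall of J and Q ignored.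

Feeding Q moves S. In ash, X has a lifetime of 0.172 s, and by then the feed has delivered 6.90 % of Q, so S stood near 38.6 at that moment. That raises the share of J, but it does not protect J.L. In maple, the 3.0 s of the run exceeds the 2.2 s half-life of J.L by the forward step to E alone, and ash stands at the same temperature.

Cold was the other lever, since the step to E has the higher activation energy, 63.0 kJ/mol against 51.0 kJ/mol for X going to L. Cooling therefore slows the loss of J.L more than the making of L. So I chose J charged whole, Q fed during the cold stretch at −40 °C, and a warm finish at 0 °C, which is birch, and I expected it to come out highest.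

The forecast named birch, with 62.2 % for birch, 39.4 % for maple, 53.8 % for ash, 59.5 % for alder and 46 % for cedar, on the ground that “L is at steady state”.

The simulation gave birch as highest, with J.L at 62.1 % in birch, 39.4 % in maple, 53.8 % in ash, 59.5 % in alder and 46.1 % in cedar. Maple held 70.6 % of X as J.L and E together at 3.00 s, below my share.

In birch at 2.56 s, just after warming, L went to J.L 2.3 times as fast as to Q.L, a reading lower than the 2.66 I had reckoned for whole charges. In the neighbour of birch charged with 3.80 equiv of Q, S falls to 1.05, close to the even mark, and at 3.00 s that flask held J.L at 45.3 %, Q.L at 44.9 % and E at 5.72 %.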